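**Remark (assumption):** the SMILES is read as (S) at C3 of both 3-hydroxybutanoate units, (R) at the carbinol carbon of the arylpropyl chain and (S) at C3 of the 3,4-dihydroxybutanoate unit. Aqueous work-up is implied after every step and is written out only where it fixes the form of a by-product.

## Structural features

The target (21) is an open-chain tetra-ester with one ring: a benzene ring that carries a carboxyl carbon on C1, hydroxyl groups on C2 and C4 and a 2-oxypropyl chain on C6 (a 6-alkyl-β-resorcylate), joined to three C4 hydroxy-acid chains. The benzoate carbonyl on C1 is esterified by O3 of methyl (S)-3-hydroxybutanoate; the side-chain oxygen is acylated by C1 of (S)-3,4-dihydroxybutanoic acid, whose O3 carries an (S)-3-hydroxybutanoyl group while its O4 is free. The four stereocenters (S, R, S, S along the chain) are isolated secondary carbinol carbons at least four atoms apart, so no relative stereocontrol is needed; each is brought in enantiopure and its C–O bond must be handled with defined retention. Fragile points are the three β-acyloxy ester units (E1cB loss of carboxylate under base), the free primary hydroxyl that is vicinal to a secondary ester (1,2-acyl shift) and γ to an ester carbonyl (lactonization), and the arylpropanol oxygen, which when free lies δ to the benzoate carbonyl and can close to a dihydroisocoumarin. The real difficulty is the tetrasubstituted arene and its ester: the C1 carbonyl is flanked by the C2 oxygen and the C6 chain, so acylation of a secondary, elimination-prone alcohol by this acid is the weak point of any esterification plan, and the arene normally costs a separate synthesis. The key step exploits the fact that the oxygens on C2 and C4 and the carboxyl carbon on C1 mark the ring as a folded 3,5,7-triketo acid: C1 maps onto an active methylene and C6 onto a ketone, so the C1–C6 ring bond and the benzoate C(=O)–O bond can be made in one operation from an acyclic chain.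

## Logic of the disconnections

**21 ⇒ 20.** The four O–CH2Ph bonds are cut (on the C2 and C4 phenol oxygens, on O4 of the dihydroxybutanoate and on O3 of the terminal hydroxybutanoate). Every free hydroxyl of 21 can be acylated or can attack a neighbouring ester, so all must stay masked to the end and be released without acid or base. The gain is one type of protecting group and a single final operation. The demand is that 20 holds nothing else that hydrogen over palladium touches.

**20 ⇒ 12 + 19.** The acyl C–O bond between the arylpropanol oxygen of 12 and C1 of 19 is cut. It is the central ester bond and divides the molecule into an aromatic and an aliphatic half, each with two stereocenters. The demand is O-acylation of a secondary alcohol (retention) by an acid with a β-acyloxy leaving group, without β-elimination and without attack of the alcohol on its own benzoate.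

**12 ⇒ 11 ⇒ 10.** The O–Si bond on the side-chain oxygen and the two phenolic O–benzyl bonds are exchanged. The side-chain oxygen must be a poor leaving group and non-nucleophilic while the ring is built, and the phenols must be inert while that oxygen is acylated. The skeleton is not simplified. The demand is conditions that the β-aroyloxy ester tolerates.

**10 ⇒ 6 + 7 (key).** Two bonds are cut together: the ring bond C1–C6 of the arene, with the C2 and C4 phenols returned to ketones, and the benzoate C(=O)–O bond to the oxygen of 7. The 1,3-pattern of ring oxygens identifies the ring as the cyclized triketo ester 9, and 9 is the adduct of 7 with acylketene 8, which is latent in the dioxinone ring of 6. The gain is the largest of the route: the tetrasubstituted benzene, its regiochemistry and the hindered ester all vanish, leaving an unbranched chain with one stereocenter and a commercial alcohol. In one sentence: 6 is heated with 7 so that the unmasked acylketene is captured and the resulting triketo ester is cycloaromatized to the arene that already carries its ester. The demand is intermolecular capture of the ketene by a secondary alcohol, aldol closure through the right methylene onto the right ketone, and survival of the β-silyloxy ketone and the β-acyloxy ester.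

**6 ⇒ 5 + 3.** The C–C bond between the central methylene (C3') and the carbonyl C4' of the side chain of 6 is cut. This separates the only stereocenter of 6, supplied by 3, from an achiral nucleophile. The demand is acylation at the terminal carbon of a dianion by an acyl donor that adds only once.

**5 ⇒ 4; 3 ⇒ 2 ⇒ 1.** The bond between the ring-attached methylene and the acetyl carbonyl of 5 is cut to give 4 and an acetyl donor. The amide C–N bond of 3 and the O–Si bond of 2 are cut to give 1. These end at commercial materials. The demand is γ-selective acylation of the dienolate of 4 and amide formation without β-elimination.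

**19 ⇒ 17.** The carboxyl carbon of 19 is traced back, through 18, to the internal carbon of a terminal alkene. An alkene is indifferent to the esterification that makes 17, so the carboxyl group needs no orthogonal protecting group. The demand is oxidative cleavage that spares benzyl ethers and does not eliminate the β-acyloxy aldehyde.

**17 ⇒ 16 + 14.** The ester bond between O2 of 16 and the carbonyl of 14 is cut to give two small enantiopure pieces. The demand is plain O-acylation with retention.

**16 ⇒ 15; 14 ⇒ 13 ⇒ 7.** The C3–C4 bond of 16 is cut (vinyl nucleophile on the terminal epoxide carbon of 15, stereocenter untouched). The O–benzyl bond and the methyl ester of 13 lead back to 7, which therefore serves twice. The demand is regioselective epoxide opening and non-basic O-benzylation.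

## Other disconnections considered

**Alternative 1:** (the first plan that comes to mind) The three ester C(=O)–O bonds are cut and the arene is kept intact. The forward key step is acylation of a methyl 3-hydroxybutanoate by the preformed acid A1, 2,4-bis(benzyloxy)-6-[(2R)-2-{[tri(propan-2-yl)silyl]oxy}propyl]benzoic acid, with inversion under Mitsunobu conditions or with retention through an activated acyl derivative. A1 would need its own sequence (side-chain introduction on a protected orsellinate or an aryl-metal species, then carboxyl adjustment), roughly as long as the chosen main line up to 11. Its carbonyl is twisted out of the ring plane and screened on both sides, so attack of a secondary alcohol on any activated form is slow and leaves time for E1cB loss from the β-hydroxy ester or for participation of the side-chain oxygen; the Mitsunobu variant trades this for dehydration of the β-hydroxy ester. The chosen plan makes the same bond by addition to an unhindered ketene carbon and builds the ring in the same flask.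

**Alternative 2:** The ring bonds C1–C2 and C5–C6 are cut. A [4+2] cycloaddition of ynoate A2, methyl (3S)-3-{[(5R)-5-{[tert-butyl(dimethyl)silyl]oxy}hex-2-ynoyl]oxy}butanoate, with a 1-alkoxy-1,3-bis(silyloxy)butadiene, followed by loss of alcohol and desilylation, would give 10 with the right regiochemistry, since the nucleophilic diene terminus bonds to the β-carbon of the ynoate. A β-alkyl ynoate is a sluggish dienophile, so temperatures well above 110 °C and an excess of a moisture-sensitive diene would be needed, which puts the β-acyloxy ester and the silyloxy chain at risk; A2 is also a Michael acceptor. The ester bond would have to be made beforehand in a separate esterification, and A2 needs an alkyne carboxylation sequence, so no step is saved and the thermal window is narrower than in the chosen plan.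

**Alternative 3:** The bond between arene C1 and the carboxyl carbon is cut. Palladium-catalysed alkoxycarbonylation of aryl bromide A3, 1,5-bis(benzyloxy)-2-bromo-3-[(2R)-2-{[tert-butyl(dimethyl)silyl]oxy}propyl]benzene, with carbon monoxide and 7 would give 11 directly. Oxidative addition into an electron-rich bromide with two ortho substituents is slow, and the equally crowded acyl-palladium species must be intercepted by a secondary alcohol that is prone to β-elimination under the base required, so reduction and elimination are expected to compete. A3 still needs a separate arene synthesis with regioselective bromination, so the arene problem is moved, not solved.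

Key step: step 5

## Route

**Step 1**  
Reactants: 1 methyl (3R)-3-hydroxybutanoate  
Product: 2 methyl (3R)-3-{[tert-butyl(dimethyl)silyl]oxy}butanoate  
Conditions: TBSCl, imidazole, DMF, 0 °C → rt  
Reagents that add atoms: tert-butyldimethylsilyl chloride, `CC(C)(C)[Si](C)(C)Cl`  
Why: Standard imidazole-promoted O-silylation of a secondary alcohol; the stereocenter is not touched, and the TBS ether is chosen because it is a poor leaving group that survives enolate chemistry, 110 °C and carbonate but is removed by buffered HF.

**Step 2**  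
Reactants: 2 methyl (3R)-3-{[tert-butyl(dimethyl)silyl]oxy}butanoate  
Product: 3 (3R)-3-{[tert-butyl(dimethyl)silyl]oxy}-N-methoxy-N-methylbutanamide  
Conditions: MeNHOMe·HCl, i-PrMgCl, THF, −20 → 0 °C  
Reagents that add atoms: N,O-dimethylhydroxylamine hydrochloride, `CNOC.Cl`  
Why: Direct aminolysis of the ester by the chloromagnesium amide formed in the flask (Weinreb amide synthesis); the low temperature and the non-nucleophilic Grignard base should avoid β-elimination, and the stereocenter is not involved.

**Step 3**  
Reactants: 4 2,2,6-trimethyl-4H-1,3-dioxin-4-one  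
Product: 5 2,2-dimethyl-6-(2-oxopropyl)-4H-1,3-dioxin-4-one  
Conditions: LiHMDS, THF, −78 °C; AcCl (0.5 equiv), −78 → −20 °C; 1 M HCl  
Reagents that add atoms: acetyl chloride, `CC(Cl)=O`  
Why: γ-Deprotonation gives the lithium dienolate of 4, which is C-acylated at the γ-carbon (vinylogous Claisen acylation); half of the dienolate serves as base for the more acidic product, and unreacted 4 is recovered.

**Step 4**  
Reactants: 5 2,2-dimethyl-6-(2-oxopropyl)-4H-1,3-dioxin-4-one, 3 (3R)-3-{[tert-butyl(dimethyl)silyl]oxy}-N-methoxy-N-methylbutanamide  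
Product: 6 6-[(6R)-6-{[tert-butyl(dimethyl)silyl]oxy}-2,4-dioxoheptyl]-2,2-dimethyl-4H-1,3-dioxin-4-one  
Conditions: 5, LDA (2.2 equiv), THF, −78 → −40 °C; then 3, −78 → −20 °C; 1 M HCl, 0 °C  
Reagents that add atoms: none  
Why: Crossed Claisen condensation of a 1,3-dicarbonyl-type dianion: the terminal, last-formed carbanion of the dianion of 5 is the most nucleophilic site and adds to the Weinreb amide, whose chelated tetrahedral intermediate prevents a second addition. The stereocenter is β to the reacting carbonyl and is not touched.

**Step 5**  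
Reactants: 6 6-[(6R)-6-{[tert-butyl(dimethyl)silyl]oxy}-2,4-dioxoheptyl]-2,2-dimethyl-4H-1,3-dioxin-4-one, 7 methyl (3S)-3-hydroxybutanoate  
Product: 10 methyl (3S)-3-({2,4-dihydroxy-6-[(2R)-2-{[tert-butyl(dimethyl)silyl]oxy}propyl]benzoyl}oxy)butanoate, via acylketene 8 (not isolated), via triketo ester 9 (not isolated)  
Conditions: 7 (2 equiv), PhMe, 110 °C; then Cs2CO3, i-PrOH/CH2Cl2, rt; then AcOH  
Reagents that add atoms: none  
Why: Heating 6 causes a retro-hetero-Diels–Alder loss of acetone to acylketene 8, whose unhindered sp carbon is attacked by the hydroxyl of 7, so the crowded benzoate C(=O)–O bond is made by addition and not by substitution at a di-ortho-substituted carbonyl; the closest known reaction type is the biomimetic dioxinone ketene-trapping and late-stage aromatization route to resorcylates. Carbonate then deprotonates the most acidic methylene of triketo ester 9 (C2, between the ester and the C3 ketone), and this carbon adds to the C7 ketone in a 6-exo-trig (6-enolendo) aldol closure that forms the future C1–C6 ring bond. Loss of water and enolization of the C3 and C5 carbonyls give the 2,4-dihydroxy-6-alkylbenzoate irreversibly, with aromatic stabilization as the driving force. No stereocenter is created: the carbinol of 7 reacts at oxygen with retention, and the silyloxy carbon is β to a ketone and not enolizable, so both configurations are carried through. The step needs intermolecular capture of 8 in preference to ketene dimerization or cyclization to a pyranone, which the excess of cheap 7 should secure, and aldol in preference to Claisen-type or lactonizing cyclization of 9, which the mild carbonate protocol should secure because the C2 carbanion is the preferred nucleophile and only the C7 ketone lies six atoms away. The silyl ether is a poor leaving group, which suppresses β-elimination next to the C7 ketone, and i-PrOH avoids ester exchange.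

**Step 6**  
Reactants: 10 methyl (3S)-3-({2,4-dihydroxy-6-[(2R)-2-{[tert-butyl(dimethyl)silyl]oxy}propyl]benzoyl}oxy)butanoate  
Product: 11 methyl (3S)-3-({2,4-bis(benzyloxy)-6-[(2R)-2-{[tert-butyl(dimethyl)silyl]oxy}propyl]benzoyl}oxy)butanoate  
Conditions: BnBr, K2CO3, Bu4NI (cat.), DMF, rt  
Reagents that add atoms: benzyl bromide, `BrCc1ccccc1`  
Why: Williamson O-benzylation of both phenols; iodide catalysis in DMF should let the hydrogen-bonded 2-OH react at room temperature, which is mild enough for the β-aroyloxy ester and the silyl ether.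

**Step 7**  
Reactants: 11 methyl (3S)-3-({2,4-bis(benzyloxy)-6-[(2R)-2-{[tert-butyl(dimethyl)silyl]oxy}propyl]benzoyl}oxy)butanoate  
Product: 12 methyl (3S)-3-({2,4-bis(benzyloxy)-6-[(2R)-2-hydroxypropyl]benzoyl}oxy)butanoate  
Conditions: HF·pyridine, pyridine, THF, 0 °C → rt  
Reagents that add atoms: none  
Why: Fluoride-mediated desilylation under buffered, weakly acidic conditions; no alkoxide is formed, and the twisted, electron-rich di-ortho-substituted benzoate is a poor acceptor, so closure to the dihydroisocoumarin and β-elimination should not compete.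

**Step 8**  
Reactants: 7 methyl (3S)-3-hydroxybutanoate  
Product: 13 methyl (3S)-3-(benzyloxy)butanoate  
Conditions: BnOC(=NH)CCl3, TfOH (cat.), CH2Cl2/cyclohexane, 0 °C → rt  
Reagents that add atoms: benzyl 2,2,2-trichloroacetimidate, `N=C(OCc1ccccc1)C(Cl)(Cl)Cl`  
Why: Acid-catalysed O-benzylation with the trichloroacetimidate; the non-basic conditions avoid retro-aldol and elimination, and the carbinol C–O bond is not broken, so (S) is retained.

**Step 9**  
Reactants: 13 methyl (3S)-3-(benzyloxy)butanoate  
Product: 14 (3S)-3-(benzyloxy)butanoic acid  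
Conditions: LiOH, THF/H2O, 0 °C → rt; 1 M HCl  
Reagents that add atoms: lithium hydroxide, `[Li+].[OH-]`  
Why: Ester saponification; benzyloxide is a poor leaving group, so E1cB elimination is not expected, and the stereocenter is untouched.

**Step 10**  
Reactants: 15 (2S)-2-[(benzyloxy)methyl]oxirane  
Product: 16 (2S)-1-(benzyloxy)pent-4-en-2-ol  
Conditions: CH2=CHMgBr, CuI (10 mol %), THF, −40 → −20 °C  
Reagents that add atoms: vinylmagnesium bromide, `C=C[Mg]Br`  
Why: Copper-catalysed SN2 opening of the epoxide by the vinyl Grignard reagent at the unsubstituted terminal carbon; the stereocenter is not the site of attack, so its configuration is kept.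

**Step 11**  
Reactants: 16 (2S)-1-(benzyloxy)pent-4-en-2-ol, 14 (3S)-3-(benzyloxy)butanoic acid  
Product: 17 (2S)-1-(benzyloxy)pent-4-en-2-yl (3S)-3-(benzyloxy)butanoate  
Conditions: EDC·HCl, DMAP (cat.), CH2Cl2, 0 °C → rt  
Reagents that add atoms: none  
Why: Steglich esterification; the acid carries only a β-benzyloxy group, a poor leaving group, and acylation at oxygen retains both configurations.

**Step 12**  
Reactants: 17 (2S)-1-(benzyloxy)pent-4-en-2-yl (3S)-3-(benzyloxy)butanoate  
Product: 19 (3S)-4-(benzyloxy)-3-{[(3S)-3-(benzyloxy)butanoyl]oxy}butanoic acid, via aldehyde 18 (not isolated)  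
Conditions: O3, CH2Cl2, −78 °C; Me2S, −78 °C → rt; then NaClO2, NaH2PO4, 2-methyl-2-butene, t-BuOH/H2O, 0 °C → rt  
Reagents that add atoms: ozone, `[O-][O+]=O`; sodium chlorite, `[Na+].[O-]Cl=O`  
Why: Ozonolysis of the terminal alkene with reductive work-up, then Pinnick oxidation of the crude aldehyde; the alkene reacts with ozone far faster than the benzyl ethers when the end point is controlled, and the buffered chlorite oxidation should not eliminate the β-acyloxy group.

**Step 13**  
Reactants: 12 methyl (3S)-3-({2,4-bis(benzyloxy)-6-[(2R)-2-hydroxypropyl]benzoyl}oxy)butanoate, 19 (3S)-4-(benzyloxy)-3-{[(3S)-3-(benzyloxy)butanoyl]oxy}butanoic acid  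
Product: 20 methyl (3S)-3-({2,4-bis(benzyloxy)-6-[(2R)-2-{[(3S)-4-(benzyloxy)-3-{[(3S)-3-(benzyloxy)butanoyl]oxy}butanoyl]oxy}propyl]benzoyl}oxy)butanoate  
Conditions: EDC·HCl, DMAP (0.3 equiv), CH2Cl2, 0 °C → rt  
Reagents that add atoms: none  
Why: Steglich esterification of the secondary alcohol; substoichiometric DMAP at 0 °C limits E1cB loss of the β-acyloxy group from the activated acid, and the carbinol C–O bond of 12 is not broken, so (R) is retained.

**Step 14**  
Reactants: 20 methyl (3S)-3-({2,4-bis(benzyloxy)-6-[(2R)-2-{[(3S)-4-(benzyloxy)-3-{[(3S)-3-(benzyloxy)butanoyl]oxy}butanoyl]oxy}propyl]benzoyl}oxy)butanoate  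
Product: 21 methyl (3S)-3-({2,4-dihydroxy-6-[(2R)-2-{[(3S)-4-hydroxy-3-{[(3S)-3-hydroxybutanoyl]oxy}butanoyl]oxy}propyl]benzoyl}oxy)butanoate  
Conditions: H2 (1 atm), 10% Pd/C, EtOAc, rt  
Reagents that add atoms: none  
Why: Hydrogenolysis of the two aryl benzyl ethers and the two alkyl benzyl ethers under neutral conditions; with no acid or base present, acyl migration to the freed primary hydroxyl, γ-lactonization and β-elimination should be avoided, and no stereocenter is affected.

## Compound list

```
1 | methyl (3R)-3-hydroxybutanoate | C[C@@H](O)CC(=O)OC | starting material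
2 | methyl (3R)-3-{[tert-butyl(dimethyl)silyl]oxy}butanoate | C[C@@H](O[Si](C)(C)C(C)(C)C)CC(=O)OC | intermediate
3 | (3R)-3-{[tert-butyl(dimethyl)silyl]oxy}-N-methoxy-N-methylbutanamide | C[C@@H](O[Si](C)(C)C(C)(C)C)CC(=O)N(C)OC | intermediate
4 | 2,2,6-trimethyl-4H-1,3-dioxin-4-one | CC1=CC(=O)OC(C)(C)O1 | starting material
5 | 2,2-dimethyl-6-(2-oxopropyl)-4H-1,3-dioxin-4-one | CC(=O)CC1=CC(=O)OC(C)(C)O1 | intermediate
6 | 6-[(6R)-6-{[tert-butyl(dimethyl)silyl]oxy}-2,4-dioxoheptyl]-2,2-dimethyl-4H-1,3-dioxin-4-one | C[C@@H](O[Si](C)(C)C(C)(C)C)CC(=O)CC(=O)CC1=CC(=O)OC(C)(C)O1 | intermediate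
7 | methyl (3S)-3-hydroxybutanoate | C[C@H](O)CC(=O)OC | starting material
8 | acylketene, (9R)-9-{[tert-butyl(dimethyl)silyl]oxy}-3,5,7-trioxodec-1-en-1-one | C[C@@H](O[Si](C)(C)C(C)(C)C)CC(=O)CC(=O)CC(=O)C=C=O | intermediate (not isolated)
9 | triketo ester, methyl (3S)-3-{[(9R)-9-{[tert-butyl(dimethyl)silyl]oxy}-3,5,7-trioxodecanoyl]oxy}butanoate | COC(=O)C[C@H](C)OC(=O)CC(=O)CC(=O)CC(=O)C[C@@H](C)O[Si](C)(C)C(C)(C)C | intermediate (not isolated)
10 | methyl (3S)-3-({2,4-dihydroxy-6-[(2R)-2-{[tert-butyl(dimethyl)silyl]oxy}propyl]benzoyl}oxy)butanoate | COC(=O)C[C@H](C)OC(=O)c1c(O)cc(O)cc1C[C@@H](C)O[Si](C)(C)C(C)(C)C | intermediate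
11 | methyl (3S)-3-({2,4-bis(benzyloxy)-6-[(2R)-2-{[tert-butyl(dimethyl)silyl]oxy}propyl]benzoyl}oxy)butanoate | COC(=O)C[C@H](C)OC(=O)c1c(OCc2ccccc2)cc(OCc2ccccc2)cc1C[C@@H](C)O[Si](C)(C)C(C)(C)C | intermediate
12 | methyl (3S)-3-({2,4-bis(benzyloxy)-6-[(2R)-2-hydroxypropyl]benzoyl}oxy)butanoate | COC(=O)C[C@H](C)OC(=O)c1c(OCc2ccccc2)cc(OCc2ccccc2)cc1C[C@@H](C)O | intermediate
13 | methyl (3S)-3-(benzyloxy)butanoate | C[C@H](OCc1ccccc1)CC(=O)OC | intermediate
14 | (3S)-3-(benzyloxy)butanoic acid | C[C@H](OCc1ccccc1)CC(=O)O | intermediate
15 | (2S)-2-[(benzyloxy)methyl]oxirane, (S)-benzyl glycidyl ether | C(OCc1ccccc1)[C@@H]1CO1 | starting material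
16 | (2S)-1-(benzyloxy)pent-4-en-2-ol | C=CC[C@@H](COCc1ccccc1)O | intermediate
17 | (2S)-1-(benzyloxy)pent-4-en-2-yl (3S)-3-(benzyloxy)butanoate | C=CC[C@@H](COCc1ccccc1)OC(=O)C[C@H](C)OCc1ccccc1 | intermediate
18 | aldehyde, (2S)-1-(benzyloxy)-4-oxobutan-2-yl (3S)-3-(benzyloxy)butanoate | O=CC[C@@H](COCc1ccccc1)OC(=O)C[C@H](C)OCc1ccccc1 | intermediate (not isolated)
19 | (3S)-4-(benzyloxy)-3-{[(3S)-3-(benzyloxy)butanoyl]oxy}butanoic acid | OC(=O)C[C@@H](COCc1ccccc1)OC(=O)C[C@H](C)OCc1ccccc1 | intermediate
20 | methyl (3S)-3-({2,4-bis(benzyloxy)-6-[(2R)-2-{[(3S)-4-(benzyloxy)-3-{[(3S)-3-(benzyloxy)butanoyl]oxy}butanoyl]oxy}propyl]benzoyl}oxy)butanoate | COC(=O)C[C@H](C)OC(=O)c1c(OCc2ccccc2)cc(OCc2ccccc2)cc1C[C@@H](C)OC(=O)C[C@@H](COCc1ccccc1)OC(=O)C[C@H](C)OCc1ccccc1 | intermediate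
21 | methyl (3S)-3-({2,4-dihydroxy-6-[(2R)-2-{[(3S)-4-hydroxy-3-{[(3S)-3-hydroxybutanoyl]oxy}butanoyl]oxy}propyl]benzoyl}oxy)butanoate | COC(=O)C[C@H](C)OC(=O)c1c(O)cc(O)cc1C[C@@H](C)OC(=O)C[C@@H](CO)OC(=O)C[C@H](C)O | target
```

## Step count and least certain steps

Total step count: 14. Longest linear sequence: 8 steps (steps 1, 2, 4, 5, 6, 7, 13 and 14, from 1 to 21).

**Step 5 (key step).** The most likely failure is inefficient capture of the acylketene by a secondary alcohol, so that ketene dimerization or cyclization of an enol oxygen onto the ketene to a pyranone takes over. Next in likelihood are lactonizing cyclization of the triketo ester with loss of the alcohol and carbonate-induced β-elimination in the hydroxybutanoate unit. The fallback keeps the ring-forming aldol aromatization but moves the difficult ester bond to an SN2 event. It sets out from 6, which is heated with allyl alcohol (primary, unhindered, no β-leaving group, usable in large excess) to give prop-2-en-1-yl (9R)-9-{[tert-butyl(dimethyl)silyl]oxy}-3,5,7-trioxodecanoate F1, aromatized in the same flask with carbonate and acid to prop-2-en-1-yl 2,4-dihydroxy-6-[(2R)-2-{[tert-butyl(dimethyl)silyl]oxy}propyl]benzoate F2. Benzylation of both phenols gives prop-2-en-1-yl 2,4-bis(benzyloxy)-6-[(2R)-2-{[tert-butyl(dimethyl)silyl]oxy}propyl]benzoate F3, and palladium(0)/morpholine deallylation gives 2,4-bis(benzyloxy)-6-[(2R)-2-{[tert-butyl(dimethyl)silyl]oxy}propyl]benzoic acid F4. A Mitsunobu reaction of F4 with 1 (PPh3, DIAD) inverts the (R)-carbinol to the (S)-ester, the carboxylate oxygen attacking the carbinol carbon so that crowding at the carbonyl is irrelevant, and the route is rejoined at 11.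

**Step 4.** The delocalized dianion may act as a base toward the α-methylene of the amide, or react sluggishly or at oxygen, and the strongly basic medium may trigger loss of silanolate from the β-silyloxy carbonyl unit. The fallback replaces the acylation by an aldol addition followed by oxidation. It sets out from 2 and 5: DIBAL-H reduction of 2 at −78 °C gives (3R)-3-{[tert-butyl(dimethyl)silyl]oxy}butanal F5. The dianion of 5 adds to F5 faster and more cleanly than to an amide, giving 6-[(6R)-6-{[tert-butyl(dimethyl)silyl]oxy}-4-hydroxy-2-oxoheptyl]-2,2-dimethyl-4H-1,3-dioxin-4-one F6 as a mixture of carbinol epimers, which is of no consequence. Dess–Martin oxidation of F6 rejoins the route at 6.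

**Step 13.** The activated form of 19 can lose its 3-acyloxy group by E1cB elimination, and the homobenzylic secondary alcohol next to an ortho-substituted ring is acylated slowly, so elimination and N-acylurea formation may outrun ester formation. The fallback builds the chain stepwise with acids that have only poor β-leaving groups. It sets out from 16, which is silylated to tert-butyl{[(2S)-1-(benzyloxy)pent-4-en-2-yl]oxy}dimethylsilane F7. Ozonolysis gives (3S)-4-(benzyloxy)-3-{[tert-butyl(dimethyl)silyl]oxy}butanal F8 (not isolated), and Pinnick oxidation gives (3S)-4-(benzyloxy)-3-{[tert-butyl(dimethyl)silyl]oxy}butanoic acid F9. Steglich coupling of F9 with 12 gives methyl (3S)-3-({2,4-bis(benzyloxy)-6-[(2R)-2-{[(3S)-4-(benzyloxy)-3-{[tert-butyl(dimethyl)silyl]oxy}butanoyl]oxy}propyl]benzoyl}oxy)butanoate F10. Buffered HF·pyridine frees methyl (3S)-3-({2,4-bis(benzyloxy)-6-[(2R)-2-{[(3S)-4-(benzyloxy)-3-hydroxybutanoyl]oxy}propyl]benzoyl}oxy)butanoate F11, and acylation of F11 with 14 (EDC, DMAP) rejoins the route at 20.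

**Step 6.** Alkylation of the hydrogen-bonded 2-OH is slow, and during this time carbonate may induce E1cB loss of the aroyloxy group from the methyl butanoate unit. The fallback changes the protecting-group plan and leaves the chelated phenol free. It sets out from 10, which with about one equivalent of benzyl bromide and K2CO3 in acetone at rt gives methyl (3S)-3-({4-(benzyloxy)-2-hydroxy-6-[(2R)-2-{[tert-butyl(dimethyl)silyl]oxy}propyl]benzoyl}oxy)butanoate F12. HF·pyridine gives methyl (3S)-3-({4-(benzyloxy)-2-hydroxy-6-[(2R)-2-hydroxypropyl]benzoyl}oxy)butanoate F13. Steglich coupling with 19, in which the hydrogen-bonded phenol is expected to stay unacylated, gives methyl (3S)-3-({4-(benzyloxy)-6-[(2R)-2-{[(3S)-4-(benzyloxy)-3-{[(3S)-3-(benzyloxy)butanoyl]oxy}butanoyl]oxy}propyl]-2-hydroxybenzoyl}oxy)butanoate F14, and hydrogenolysis of its three benzyl ethers rejoins the route at 21.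

## Further compounds

```
F1 | step 5 | prop-2-en-1-yl (9R)-9-{[tert-butyl(dimethyl)silyl]oxy}-3,5,7-trioxodecanoate | C=CCOC(=O)CC(=O)CC(=O)CC(=O)C[C@@H](C)O[Si](C)(C)C(C)(C)C
F2 | step 5 | prop-2-en-1-yl 2,4-dihydroxy-6-[(2R)-2-{[tert-butyl(dimethyl)silyl]oxy}propyl]benzoate | C=CCOC(=O)c1c(O)cc(O)cc1C[C@@H](C)O[Si](C)(C)C(C)(C)C
F3 | step 5 | prop-2-en-1-yl 2,4-bis(benzyloxy)-6-[(2R)-2-{[tert-butyl(dimethyl)silyl]oxy}propyl]benzoate | C=CCOC(=O)c1c(OCc2ccccc2)cc(OCc2ccccc2)cc1C[C@@H](C)O[Si](C)(C)C(C)(C)C
F4 | step 5 | 2,4-bis(benzyloxy)-6-[(2R)-2-{[tert-butyl(dimethyl)silyl]oxy}propyl]benzoic acid | OC(=O)c1c(OCc2ccccc2)cc(OCc2ccccc2)cc1C[C@@H](C)O[Si](C)(C)C(C)(C)C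
F5 | step 4 | (3R)-3-{[tert-butyl(dimethyl)silyl]oxy}butanal | C[C@@H](O[Si](C)(C)C(C)(C)C)CC=O
F6 | step 4 | 6-[(6R)-6-{[tert-butyl(dimethyl)silyl]oxy}-4-hydroxy-2-oxoheptyl]-2,2-dimethyl-4H-1,3-dioxin-4-one (both C4' epimers) | C[C@@H](O[Si](C)(C)C(C)(C)C)CC(O)CC(=O)CC1=CC(=O)OC(C)(C)O1
F7 | step 13 | tert-butyl{[(2S)-1-(benzyloxy)pent-4-en-2-yl]oxy}dimethylsilane | C=CC[C@@H](COCc1ccccc1)O[Si](C)(C)C(C)(C)C
F8 | step 13 | (3S)-4-(benzyloxy)-3-{[tert-butyl(dimethyl)silyl]oxy}butanal | O=CC[C@@H](COCc1ccccc1)O[Si](C)(C)C(C)(C)C
F9 | step 13 | (3S)-4-(benzyloxy)-3-{[tert-butyl(dimethyl)silyl]oxy}butanoic acid | OC(=O)C[C@@H](COCc1ccccc1)O[Si](C)(C)C(C)(C)C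
F10 | step 13 | methyl (3S)-3-({2,4-bis(benzyloxy)-6-[(2R)-2-{[(3S)-4-(benzyloxy)-3-{[tert-butyl(dimethyl)silyl]oxy}butanoyl]oxy}propyl]benzoyl}oxy)butanoate | COC(=O)C[C@H](C)OC(=O)c1c(OCc2ccccc2)cc(OCc2ccccc2)cc1C[C@@H](C)OC(=O)C[C@@H](COCc1ccccc1)O[Si](C)(C)C(C)(C)C
F11 | step 13 | methyl (3S)-3-({2,4-bis(benzyloxy)-6-[(2R)-2-{[(3S)-4-(benzyloxy)-3-hydroxybutanoyl]oxy}propyl]benzoyl}oxy)butanoate | COC(=O)C[C@H](C)OC(=O)c1c(OCc2ccccc2)cc(OCc2ccccc2)cc1C[C@@H](C)OC(=O)C[C@@H](COCc1ccccc1)O
F12 | step 6 | methyl (3S)-3-({4-(benzyloxy)-2-hydroxy-6-[(2R)-2-{[tert-butyl(dimethyl)silyl]oxy}propyl]benzoyl}oxy)butanoate | COC(=O)C[C@H](C)OC(=O)c1c(O)cc(OCc2ccccc2)cc1C[C@@H](C)O[Si](C)(C)C(C)(C)C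
F13 | step 6 | methyl (3S)-3-({4-(benzyloxy)-2-hydroxy-6-[(2R)-2-hydroxypropyl]benzoyl}oxy)butanoate | COC(=O)C[C@H](C)OC(=O)c1c(O)cc(OCc2ccccc2)cc1C[C@@H](C)O
F14 | step 6 | methyl (3S)-3-({4-(benzyloxy)-6-[(2R)-2-{[(3S)-4-(benzyloxy)-3-{[(3S)-3-(benzyloxy)butanoyl]oxy}butanoyl]oxy}propyl]-2-hydroxybenzoyl}oxy)butanoate | COC(=O)C[C@H](C)OC(=O)c1c(O)cc(OCc2ccccc2)cc1C[C@@H](C)OC(=O)C[C@@H](COCc1ccccc1)OC(=O)C[C@H](C)OCc1ccccc1
A1 | alternative 1 | 2,4-bis(benzyloxy)-6-[(2R)-2-{[tri(propan-2-yl)silyl]oxy}propyl]benzoic acid | OC(=O)c1c(OCc2ccccc2)cc(OCc2ccccc2)cc1C[C@@H](C)O[Si](C(C)C)(C(C)C)C(C)C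
A2 | alternative 2 | methyl (3S)-3-{[(5R)-5-{[tert-butyl(dimethyl)silyl]oxy}hex-2-ynoyl]oxy}butanoate | COC(=O)C[C@H](C)OC(=O)C#CC[C@@H](C)O[Si](C)(C)C(C)(C)C
A3 | alternative 3 | 1,5-bis(benzyloxy)-2-bromo-3-[(2R)-2-{[tert-butyl(dimethyl)silyl]oxy}propyl]benzene | Brc1c(OCc2ccccc2)cc(OCc2ccccc2)cc1C[C@@H](C)O[Si](C)(C)C(C)(C)C
```
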